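## Retrosynthetic overview

1. The target is traced back to the Δ2-ene 27 by a final Wittig methylenation at C16, acid deprotection and exo-face osmylation. Ring A comes from ring-closing metathesis (C2=C3), the 19,20-lactone from lactonisation of the C20 alcohol onto the C19 ester, and C4 is quaternised on the lactone enolate.
2. The quaternary C10 comes from allylation of a C20 thioester enolate. Ring B (C5–C6–C8–C9–C10) comes from a photochemical Wolff ring contraction of a six-membered 10-diazo-20-ketone: C20 leaves the ring and the C5–C10 bond forms.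
3. Enabling feature: the angular one-carbon substituent C20 on quaternary C10, flanked by C5 in the five-membered ring B, is a cyclohexanone (C5–C20(=O)–C10) minus one ring atom, and that cyclohexanone is a Diels–Alder retron.
4. The cyclohexanone comes from an endo Diels–Alder reaction of silyloxydiene 7 with dienal 3 (sets C6, C8, C9), with C5 set by radical alkylation. Ring D comes from a 5-exo acyl radical cyclisation onto the C12=C13 alkene.
5. Ring order: C (Diels–Alder), six-membered precursor of B (Diels–Alder), B (Wolff), D (acyl radical), lactone, A (metathesis).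

Key step: step 8

Assumption: gibberellane numbering (C1–C20) is used for all intermediates; the side-chain carbon C4 (until step 14) and C10 (steps 8–11) are carried as epimer mixtures, which is harmless because both centres are enolised later.

## Route

Step 1
Reactants: 1 buta-1,3-diene; 2 prop-2-ynal
Product: 3 cyclohexa-1,4-diene-1-carbaldehyde
Conditions: PhMe, hydroquinone (cat.), sealed tube, 60 °C
Reagents that add atoms: none
Why: A thermal Diels–Alder reaction of butadiene with the acetylenic aldehyde should give the 1,4-cyclohexadiene whose conjugated C8=C9 bond is the next dienophile and whose isolated C12=C13 bond is kept for ring D; no stereocentre is formed.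

Step 2
Reactants: 4 tert-butyl (triphenylphosphoranylidene)acetate; 5 2-oxopropanal
Product: 6 tert-butyl (2E)-4-oxopent-2-enoate
Conditions: CH2Cl2, 23 °C
Reagents that add atoms: none
Why: Wittig olefination with a stabilised ylide should react only at the aldehyde carbonyl of methylglyoxal and give the (E)-enoate.

Step 3
Reactants: 6 tert-butyl (2E)-4-oxopent-2-enoate
Product: 7 silyloxydiene
Conditions: i-Pr3SiOTf, Et3N, CH2Cl2, 0 °C
Reagents that add atoms: triisopropylsilyl trifluoromethanesulfonate, CC(C)[Si](C(C)C)(C(C)C)OS(=O)(=O)C(F)(F)F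
Why: Soft enolisation and O-silylation of the methyl ketone, the only enolisable position, should give the cross-conjugated 2-silyloxydiene.

Step 4
Reactants: 3 cyclohexa-1,4-diene-1-carbaldehyde; 7 silyloxydiene
Product: 8 cis-fused cycloadduct
Conditions: (R)-B-(o-tolyl)oxazaborolidine from (R)-α,α-diphenylprolinol, protonated with HNTf2 (20 mol %), CH2Cl2, −78 → −20 °C
Reagents that add atoms: none
Why: In this catalytic enantioselective Diels–Alder reaction the CH2 terminus of the silyloxydiene should bond to the β-carbon C9 of the activated enal and the ester-bearing terminus to C8; endo orientation of the formyl group places the C6 ester cis to it, suprafacial addition makes the ring fusion cis, and the chiral oxazaborolidinium shields one face of the s-trans enal, so that C6, C8 and C9 are set in the sense of the target (the catalyst enantiomer is chosen accordingly).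

Step 5
Reactants: 8 cis-fused cycloadduct; 9 methyl 2-bromopropanoate
Product: 10 keto aldehyde
Conditions: fac-Ir(ppy)3 (1 mol %), 2,6-lutidine, MeCN, blue LEDs (450 nm), 23 °C; aqueous work-up
Reagents that add atoms: none
Why: In this photoredox radical α-alkylation of a silyl enol ether the electrophilic 1-(methoxycarbonyl)ethyl radical should add to the regiodefined enol ether carbon C5 anti to the neighbouring C6 ester, and oxidation and desilylation of the α-silyloxy radical give the C20 ketone; the trans C5 centre is also the thermodynamic epimer because it is enolisable.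

Step 6
Reactants: 10 keto aldehyde; 11 (methoxymethyl)triphenylphosphonium chloride
Product: 12 enol ether ketone
Conditions: 11, KN(SiMe3)2, THF, 0 °C; then 10, −78 → 0 °C
Reagents that add atoms: none
Why: Wittig methoxymethylenation should take place at the non-enolisable neopentyl aldehyde rather than at the hindered ketone and adds C16 as a masked aldehyde.

Step 7
Reactants: 12 enol ether ketone
Product: 14 diazo ketone, via trifluoroacetyl ketone 13 (not isolated)
Conditions: LiN(SiMe3)2, THF, −78 °C; CF3CO2CH2CF3; then MeSO2N3, Et3N, H2O, MeCN, 23 °C; aqueous NH4Cl work-up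
Reagents that add atoms: methanesulfonyl azide, CS(=O)(=O)N=[N+]=[N-]
Why: In this deacylative Regitz-type diazo transfer the kinetic lithium enolate should form at the CH2 position C10 rather than at the substituted C5, is trifluoroacetylated there, and the activated position accepts the diazo group from mesyl azide with loss of the trifluoroacetyl group.

Step 8
Reactants: 14 diazo ketone
Product: 16 thioester, via ketene 15 (not isolated)
Conditions: hν (365 nm LEDs), EtSH (10 equiv), 2,4,6-collidine (0.2 equiv), THF, 0 °C
Reagents that add atoms: ethanethiol, CCS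
Why: Excitation of the cyclic α-diazo ketone, whose diazo and carbonyl groups are held s-cis by the ring, expels N2 while the C5–C20 bond shifts to the diazo carbon C10 (Wolff rearrangement), so that the C5–C10 bond forms, C20 leaves the ring as the ketene carbon of 15, and ethanethiol adds to the ketene to give the thioester. The closest known reaction type is the photochemical Wolff ring contraction of 2-diazocyclohexanones to cyclopentanecarboxylic acid derivatives, a standard ring contraction of terpenoid and steroid cyclohexanones. Ring B (C5–C6–C8–C9–C10) is closed by a 1,2-alkyl shift with ring contraction, not by an exo or endo cyclisation, and ring C and the cis ring fusion are untouched. C5 migrates with retention, so its configuration (trans to the C6 ester, set in step 5) is carried into the five-membered ring; the C10–H centre arises as a mixture on tautomerisation of the thioester enol and is erased in step 12. The step needs migration to win over a 1,2-hydride shift from C9 and over S–H insertion of a free keto-carbene, which the concerted pathway of s-cis-locked cyclic diazo ketones should secure, and it needs C20 to end on C10 rather than on C5, which is fixed by the regioselective diazo transfer of step 7.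

Step 9
Reactants: 16 thioester
Product: 17 aldehyde
Conditions: 1 M HCl, THF, 23 °C
Reagents that add atoms: water, O
Why: Acid hydrolysis of the enol ether unmasks the C16 aldehyde, while the tert-butyl ester, thioester and methyl ester are stable to dilute aqueous acid.

Step 10
Reactants: 17 aldehyde
Product: 18 tricyclic ketone
Conditions: tert-dodecanethiol (0.5 equiv), 2,2'-azobis(isobutyronitrile) (0.2 equiv), PhCl, 85 °C
Reagents that add atoms: none
Why: In this thiol-catalysed radical hydroacylation the acyl radical formed by hydrogen abstraction from the aldehyde should cyclise 5-exo-trig onto C13 of the ring C alkene (the tether on C8 reaches only the face cis to C15, which fixes C13), and the thiol returns hydrogen to C12.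

Step 11
Reactants: 18 tricyclic ketone
Product: 19 dioxolane
Conditions: (Me3SiOCH2)2, Me3SiOTf (5 mol %), CH2Cl2, −78 → −20 °C
Reagents that add atoms: 1,2-bis(trimethylsilyloxy)ethane, C[Si](C)(C)OCCO[Si](C)(C)C
Why: Ketalisation with the bis-silyl ether of ethylene glycol protects the only ketone, so that the thioester is the most acidic and most reducible carbonyl group in the following steps.

Step 12
Reactants: 19 dioxolane; 20 3-bromoprop-1-ene
Product: 21 allyl thioester
Conditions: LiN(SiMe3)2 (1.05 equiv), THF, −78 °C; then 20, DMPU, −78 → −40 °C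
Reagents that add atoms: none
Why: In this enolate alkylation the thioester α-hydrogen is several pK units more acidic than those of the two carboxylic esters, so one equivalent of base should enolise C10 selectively, and allyl bromide enters on the β-face, anti to the α-oriented C11 on C9 and to the α-oriented side chain on C5, which sets the quaternary C10 with C20 α.

Step 13
Reactants: 21 allyl thioester
Product: 23 lactone, via hydroxy ester 22 (not isolated)
Conditions: NaBH4, THF/MeOH (10:1), 0 → 23 °C; then DBU (cat.), PhMe, 80 °C
Reagents that add atoms: none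
Why: Chemoselective borohydride reduction of the thioester in the presence of the carboxylic esters gives the C20 alcohol, which is cis to the propanoate side chain on the cyclopentane and closes the six-membered 19,20-lactone by base-catalysed transesterification.

Step 14
Reactants: 23 lactone; 24 phenyl vinyl sulfoxide
Product: 25 sulfoxide
Conditions: LiN(i-Pr)2, THF, −78 °C; then 24, −78 → −20 °C; aqueous NH4Cl work-up
Reagents that add atoms: none
Why: Michael addition of the lactone enolate to phenyl vinyl sulfoxide (a vinyl cation equivalent) should occur on the convex face of the cis-fused lactone–cyclopentane bicycle, the face that carries the C10 allyl group, which sets the quaternary C4 with the methyl group on the ring B side.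

Step 15
Reactants: 25 sulfoxide
Product: 26 vinyl lactone
Conditions: PhMe, CaCO3, 110 °C
Reagents that add atoms: none
Why: Thermal syn-elimination of the sulfoxide, for which only the C3 hydrogens are β, unveils the vinyl group.

Step 16
Reactants: 26 vinyl lactone
Product: 27 pentacyclic alkene
Conditions: second-generation Grubbs catalyst RuCl2(=CHPh)(PCy3)(H2IMes) (5 mol %), CH2Cl2, 40 °C
Reagents that add atoms: none
Why: Ring-closing metathesis between the 1,3-cis-diaxial allyl and vinyl groups on the lactone ring should close ring A as the bridged cyclohexene with the C2=C3 double bond.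

Step 17
Reactants: 27 pentacyclic alkene
Product: 28 diol
Conditions: OsO4 (5 mol %), N-methylmorpholine N-oxide, acetone/H2O, 23 °C
Reagents that add atoms: osmium tetroxide, O=[Os](=O)(=O)=O; N-methylmorpholine N-oxide, C[N+]1([O-])CCOCC1; water, O
Why: In this Upjohn dihydroxylation osmium tetroxide should add to the exo (β) face of the bicyclo[3.3.1]nonene, the endo face being blocked by the lactone bridge, which gives the cis-2β,3β-diol.

Step 18
Reactants: 28 diol
Product: 29 keto acid
Conditions: CF3CO2H/CH2Cl2/H2O (10:10:1), 23 °C; then MeOH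
Reagents that add atoms: water, O
Why: Aqueous acid hydrolyses the dioxolane and cleaves the tert-butyl ester by loss of isobutene while lactone and diol are stable; this is done before methylenation because the exocyclic alkene would not tolerate strong acid.

Step 19
Reactants: 29 keto acid; 30 methyltriphenylphosphonium bromide
Product: 33 CNP0332607.1, via silylated ketone 31 (not isolated), via silylated alkene 32 (not isolated)
Conditions: Me3SiCl, Et3N, THF, 0 °C; Ph3P=CH2 (from 30, KOt-Bu), THF, 23 °C; then AcOH/H2O/THF
Reagents that add atoms: none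
Why: Wittig methylenation of the 16-ketone after transient silylation of the hydroxyl and carboxyl groups (which prevents base-induced retro-aldol epimerisation at C3), followed by mild acidic desilylation, installs the C16=C17 methylene group last, so that it never meets osmium tetroxide or strong acid.

## Compound list

1 | buta-1,3-diene | C=CC=C | starting material
2 | prop-2-ynal | C#CC=O | starting material
3 | cyclohexa-1,4-diene-1-carbaldehyde | O=CC1=CCC=CC1 | intermediate
4 | tert-butyl (triphenyl-λ5-phosphanylidene)acetate | CC(C)(C)OC(=O)C=P(c1ccccc1)(c1ccccc1)c1ccccc1 | starting material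
5 | 2-oxopropanal (methylglyoxal, aqueous solution) | CC(=O)C=O | starting material
6 | tert-butyl (2E)-4-oxopent-2-enoate | CC(=O)/C=C/C(=O)OC(C)(C)C | intermediate
7 | tert-butyl (2E)-4-[(triisopropylsilyl)oxy]penta-2,4-dienoate | C=C(O[Si](C(C)C)(C(C)C)C(C)C)/C=C/C(=O)OC(C)(C)C | intermediate
8 | tert-butyl 8a-formyl-3-[(triisopropylsilyl)oxy]-1,4,4a,5,8,8a-hexahydronaphthalene-1-carboxylate, cis-fused, with the ester (on C6), the formyl group (C15 on C8) and the ring-fusion hydrogen (on C9) on the same (β) face | O=C[C@]12CC=CC[C@H]1CC(O[Si](C(C)C)(C(C)C)C(C)C)=C[C@@H]2C(=O)OC(C)(C)C | intermediate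
9 | methyl 2-bromopropanoate (racemic) | CC(Br)C(=O)OC | starting material
10 | keto aldehyde: as 8, but with a C20 ketone and a 1-methoxy-1-oxopropan-2-yl group on C5, trans to the C6 ester (epimers at side-chain C4) | O=C[C@]12CC=CC[C@H]1CC(=O)[C@@H](C(C)C(=O)OC)[C@@H]2C(=O)OC(C)(C)C | intermediate
11 | (methoxymethyl)triphenylphosphonium chloride | COC[P+](c1ccccc1)(c1ccccc1)c1ccccc1.[Cl-] | starting material
12 | enol ether ketone: as 10, with the formyl group converted into a 2-methoxyethenyl group (E/Z mixture) | COC=C[C@]12CC=CC[C@H]1CC(=O)[C@@H](C(C)C(=O)OC)[C@@H]2C(=O)OC(C)(C)C | intermediate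
13 | C10-trifluoroacetyl derivative of 12 | COC=C[C@]12CC=CC[C@H]1C(C(=O)C(F)(F)F)C(=O)[C@@H](C(C)C(=O)OC)[C@@H]2C(=O)OC(C)(C)C | intermediate
14 | 10-diazo-20-ketone (diazo group on the CH2 carbon next to the ring fusion) | COC=C[C@]12CC=CC[C@H]1C(=[N+]=[N-])C(=O)[C@@H](C(C)C(=O)OC)[C@@H]2C(=O)OC(C)(C)C | intermediate
15 | ring-contracted ketene (C10=C20=O exocyclic to the new cyclopentane ring B; C5 configuration retained) | COC=C[C@]12CC=CC[C@H]1C(=C=O)[C@@H](C(C)C(=O)OC)[C@@H]2C(=O)OC(C)(C)C | intermediate
16 | S-ethyl thioester on C10 of the cis-fused hydrindene (rings B and C); C5 side chain trans to the C6 tert-butyl ester; C10 epimers | COC=C[C@]12CC=CC[C@H]1C(C(=O)SCC)[C@@H](C(C)C(=O)OC)[C@@H]2C(=O)OC(C)(C)C | intermediate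
17 | aldehyde: as 16, with a 2-oxoethyl group (C15–C16) on C8 | O=CC[C@]12CC=CC[C@H]1C(C(=O)SCC)[C@@H](C(C)C(=O)OC)[C@@H]2C(=O)OC(C)(C)C | intermediate
18 | tricyclic 16-ketone: rings B, C and D, with the bicyclo[3.2.1]octanone bridge (C15–C16) on the β-face | O=C1C[C@]23C[C@H]1CC[C@H]2C(C(=O)SCC)[C@@H](C(C)C(=O)OC)[C@@H]3C(=O)OC(C)(C)C | intermediate
19 | 16,16-ethylenedioxy derivative of 18 | O1CCOC12C[C@]34C[C@H]2CC[C@H]3C(C(=O)SCC)[C@@H](C(C)C(=O)OC)[C@@H]4C(=O)OC(C)(C)C | intermediate
20 | 3-bromoprop-1-ene | C=CCBr | starting material
21 | C10-allyl thioester (allyl β, thioester carbon C20 α) | O1CCOC12C[C@]34C[C@H]2CC[C@H]3[C@@](CC=C)(C(=O)SCC)[C@@H](C(C)C(=O)OC)[C@@H]4C(=O)OC(C)(C)C | intermediate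
22 | C20 primary alcohol (hydroxymethyl on C10, α) | O1CCOC12C[C@]34C[C@H]2CC[C@H]3[C@@](CC=C)(CO)[C@@H](C(C)C(=O)OC)[C@@H]4C(=O)OC(C)(C)C | intermediate
23 | 19,20-lactone (δ-lactone cis-fused to ring B; C4–H, epimers at C4) | O1CCOC12C[C@]34C[C@H]2CC[C@H]3[C@@]5(CC=C)COC(=O)C(C)[C@H]5[C@@H]4C(=O)OC(C)(C)C | intermediate
24 | (ethenesulfinyl)benzene (phenyl vinyl sulfoxide) | C=CS(=O)c1ccccc1 | starting material
25 | C4-[2-(phenylsulfinyl)ethyl] lactone (C4 quaternary; new chain cis to the C10 allyl group) | O1CCOC12C[C@]34C[C@H]2CC[C@H]3[C@@]5(CC=C)COC(=O)[C@](C)(CCS(=O)c6ccccc6)[C@H]5[C@@H]4C(=O)OC(C)(C)C | intermediate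
26 | C4-vinyl lactone | O1CCOC12C[C@]34C[C@H]2CC[C@H]3[C@@]5(CC=C)COC(=O)[C@](C)(C=C)[C@H]5[C@@H]4C(=O)OC(C)(C)C | intermediate
27 | pentacyclic 2-ene: 16,16-ethylenedioxy-17-nor-gibberell-2-ene 19,20-lactone 7-tert-butyl ester | O1CCOC12C[C@]34C[C@H]2CC[C@H]3[C@]56COC(=O)[C@](C)(C=CC5)[C@H]6[C@@H]4C(=O)OC(C)(C)C | intermediate
28 | 2β,3β-diol of 27 | O1CCOC12C[C@]34C[C@H]2CC[C@H]3[C@]56COC(=O)[C@](C)([C@@H](O)[C@@H](O)C5)[C@H]6[C@@H]4C(=O)OC(C)(C)C | intermediate
29 | 2β,3β-dihydroxy-16-oxo-17-nor 19,20-lactone 7-carboxylic acid | O=C1C[C@]23C[C@H]1CC[C@H]2[C@]12COC(=O)[C@](C)([C@@H](O)[C@@H](O)C1)[C@H]2[C@@H]3C(=O)O | intermediate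
30 | methyltriphenylphosphonium bromide | C[P+](c1ccccc1)(c1ccccc1)c1ccccc1.[Br-] | starting material
31 | tris(trimethylsilyl) derivative of 29 (2-O, 3-O and carboxyl) | O=C1C[C@]23C[C@H]1CC[C@H]2[C@]12COC(=O)[C@](C)([C@@H](O[Si](C)(C)C)[C@@H](O[Si](C)(C)C)C1)[C@H]2[C@@H]3C(=O)O[Si](C)(C)C | intermediate
32 | tris(trimethylsilyl) derivative of 33 | C=C1C[C@]23C[C@H]1CC[C@H]2[C@]12COC(=O)[C@](C)([C@@H](O[Si](C)(C)C)[C@@H](O[Si](C)(C)C)C1)[C@H]2[C@@H]3C(=O)O[Si](C)(C)C | intermediate
33 | CNP0332607.1: 2β,3β-dihydroxy-16-methylene 19,20-lactone 7-carboxylic acid | C=C1C[C@]23C[C@H]1CC[C@H]2[C@]12COC(=O)[C@](C)([C@@H](O)[C@@H](O)C1)[C@H]2[C@@H]3C(=O)O | target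

## Summary

Total step count: 19. Longest linear sequence: 18 steps (from 4 and 5, steps 2–19); step 1 is a one-step side branch.

Steps most likely to fail:

- **Step 4.** The ester-deactivated diene and the hindered α,β-disubstituted enal may react too slowly, or with insufficient enantiofacial control, under the chiral catalyst. Fallback: setting out from 3 and 7, the cycloaddition is promoted by Me2AlCl (CH2Cl2, −78 °C) without a chiral catalyst, which should give 8 together with its enantiomer, ent-adduct F1. Condensation of the mixture with (S)-1-amino-2-(methoxymethyl)pyrrolidine gives two diastereomeric hydrazones, hydrazone F2 (from 8) and hydrazone F3 (from F1), which are separated by chromatography. F2 is cleaved with aqueous oxalic acid in a two-phase system, and the route is rejoined at 8.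

- **Step 10.** The cyclised radical may undergo a 1,2-acyl shift (6-endo-type product with a bicyclo[2.2.2] skeleton) before hydrogen transfer, or the thiol may be consumed by addition to the alkene. Fallback: setting out from 17, a Lewis acid-promoted intramolecular carbonyl-ene reaction (Me2AlCl, CH2Cl2, −78 °C) bonds C16 to C13 with transfer of an allylic hydrogen from C11 and should give homoallylic alcohol F4. Diimide (TsNHNH2, NaOAc) saturates the C11=C12 bond to give alcohol F5, and oxidation with 1,1,1-triacetoxy-1,1-dihydro-1,2-benziodoxol-3(1H)-one returns to the route at 18.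

- **Step 14.** Facial selectivity in the intermolecular quaternisation of C4 may be poor, because the convex face is also the face of the axial C10 allyl group. Fallback: setting out from 23, the lactone enolate (LiN(i-Pr)2) is brominated with CBr4 to give α-bromo lactone F6. Hydroboration of the allyl group with 9-BBN and oxidation with NaBO3 give primary alcohol F7, and oxidation as above gives aldehyde F8. SmI2 (THF, −78 °C) then effects an intramolecular Reformatsky reaction, in which the C4 samarium enolate can reach the C3 aldehyde only on the face that carries the C1–C3 chain, to give β-hydroxy lactone F9 with ring A closed. Dehydration with methyl N-(triethylammoniumsulfonyl)carbamate, possible only towards C2, returns to the route at 27; 25 and 26 are bypassed.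

## Further compounds

F1 | step 4 | ent-adduct: enantiomer of 8 | O=C[C@@]12CC=CC[C@@H]1CC(O[Si](C(C)C)(C(C)C)C(C)C)=C[C@H]2C(=O)OC(C)(C)C
F2 | step 4 | hydrazone of 8 with (S)-1-amino-2-(methoxymethyl)pyrrolidine | COC[C@@H]1CCCN1/N=C/[C@]12CC=CC[C@H]1CC(O[Si](C(C)C)(C(C)C)C(C)C)=C[C@@H]2C(=O)OC(C)(C)C
F3 | step 4 | hydrazone of F1 with (S)-1-amino-2-(methoxymethyl)pyrrolidine | COC[C@@H]1CCCN1/N=C/[C@@]12CC=CC[C@@H]1CC(O[Si](C(C)C)(C(C)C)C(C)C)=C[C@H]2C(=O)OC(C)(C)C
F4 | step 10 | homoallylic alcohol: 16-hydroxy tricycle with C11=C12 double bond (C16 epimers) | OC1C[C@]23C[C@H]1C=C[C@H]2C(C(=O)SCC)[C@@H](C(C)C(=O)OC)[C@@H]3C(=O)OC(C)(C)C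
F5 | step 10 | alcohol: saturated 16-hydroxy tricycle (C16 epimers) | OC1C[C@]23C[C@H]1CC[C@H]2C(C(=O)SCC)[C@@H](C(C)C(=O)OC)[C@@H]3C(=O)OC(C)(C)C
F6 | step 14 | α-bromo lactone: 4-bromo derivative of 23 (C4 epimers) | O1CCOC12C[C@]34C[C@H]2CC[C@H]3[C@@]5(CC=C)COC(=O)C(C)(Br)[C@H]5[C@@H]4C(=O)OC(C)(C)C
F7 | step 14 | primary alcohol: 3-hydroxypropyl group on C10 | O1CCOC12C[C@]34C[C@H]2CC[C@H]3[C@@]5(CCCO)COC(=O)C(C)(Br)[C@H]5[C@@H]4C(=O)OC(C)(C)C
F8 | step 14 | aldehyde: 3-oxopropyl group on C10 | O1CCOC12C[C@]34C[C@H]2CC[C@H]3[C@@]5(CCC=O)COC(=O)C(C)(Br)[C@H]5[C@@H]4C(=O)OC(C)(C)C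
F9 | step 14 | β-hydroxy lactone: ring A closed, 3-hydroxy (C3 epimers), C4 quaternary | O1CCOC12C[C@]34C[C@H]2CC[C@H]3[C@]56COC(=O)[C@](C)(C(O)CC5)[C@H]6[C@@H]4C(=O)OC(C)(C)C
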